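**Retrosynthetic overview**
- The target comes from its racemate by a chiral-base kinetic resolution; the racemate comes from a 3,6-dihydro-1,2-dioxin-3-ol by acid-catalysed ketalisation in MeOH, which sets C6 relative to C3.
- Key disconnection: the C3–O bond of the dioxinol is made by a carbon radical trapping triplet O2, after Mn–H hydrogen-atom transfer to a (2E,4Z)-6-oxo-2,4-dienoate; the peroxide ring then closes on the ketone.
- The keto-dienoate comes from Rh-carbenoid unravelling of 2-hexadecylfuran with methyl diazoacetate; the furan is a masked Z-enone.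
- 2-Hexadecylfuran comes from hydrogenation of a furyl diyne assembled from 1-octyne, 1-bromo-6-chlorohexane and 2-ethynylfuran.
- Ring order: the purchased furan ring is opened in step 3; the only ring formed is the 1,2-dioxine (step 4).

Assumption: methyl diazoacetate and 2-ethynylfuran are taken as purchasable, and the quinidine-derived catalyst in step 6 is taken to consume the (3R,6R) enantiomer (if the first run retains the antipode, its quinine-derived pseudo-enantiomer is used in the same step).

**Step 1**
Reactants: 1 1-octyne; 2 1-bromo-6-chlorohexane; 3 2-ethynylfuran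
Product: 7 2-(hexadeca-1,9-diyn-1-yl)furan, via lithium oct-1-yn-1-ide 4 (not isolated), via 1-chlorotetradec-7-yne 5 (not isolated), via lithium 2-(furan-2-yl)ethyn-1-ide 6 (not isolated)
Conditions: 1, n-BuLi, THF, −78 → 0 °C; 2, DMPU, 0 → 23 °C; then 3 + n-BuLi (pre-mixed, THF, −78 °C), NaI (cat.), 60 °C
Reagents that add atoms: none
Why: Two consecutive SN2 alkylations of lithium acetylides use the large Br over Cl leaving-group difference (bromide first, then the chloride under Finkelstein catalysis) to build the unbranched C16 chain on the furan in one pot, with no stereocentre formed.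

**Step 2**
Reactants: 7 2-(hexadeca-1,9-diyn-1-yl)furan
Product: 8 2-hexadecylfuran
Conditions: H2 (1 atm), 10 % Pd/C, EtOAc, 23 °C, stopped after 4 equiv H2
Reagents that add atoms: none
Why: Heterogeneous catalytic hydrogenation saturates both triple bonds far faster than the aromatic furan at 1 atm in a neutral solvent, leaving the furan as a masked Z-enone.

**Step 3**
Reactants: 8 2-hexadecylfuran; 9 methyl diazoacetate
Product: 11 methyl (2E,4Z)-6-oxodocosa-2,4-dienoate, via oxabicyclohexene ester 10 (not isolated)
Conditions: Rh2(OAc)4 (1 mol %), CH2Cl2, 23 °C, slow addition of 9 (syringe pump), dark; rapid filtration through neutral silica, used at once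
Reagents that add atoms: none
Why: Rh(II)-carbenoid cyclopropanation of the unsubstituted 4,5-bond of the 2-alkylfuran and spontaneous ring opening of the donor–acceptor cyclopropane (Wenkert-type furan unravelling) give the keto-dienoate, with the 4Z bond inherited from the ring and the 2E bond from the exo ester.

**Step 4**
Reactants: 11 methyl (2E,4Z)-6-oxodocosa-2,4-dienoate
Product: 13 methyl 2-(6-hexadecyl-6-hydroxy-3,6-dihydro-1,2-dioxin-3-yl)acetate, via Z-hydroperoxy enone 12 (not isolated)
Conditions: Mn(dpm)3 (5 mol %), PhSiH3 (1.2 equiv), O2 (1 atm), i-PrOH/CH2Cl2, 0 °C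
Reagents that add atoms: dioxygen (O=O)
Why: Proposed new method: a vinylogous Mukaiyama–Isayama hydroperoxidation in which Mn–H transfers H• to C2 (the diene terminus δ to the stronger acceptor, the ketone, giving the most delocalised 1-oxopentadienyl radical), triplet O2 traps that radical at C3 (γ, retaining enone conjugation and, because O2 capture outruns allyl rotation, the 4Z geometry), and the resulting Z-γ-hydroperoxy enone closes onto the ketone as a peroxy-hemiketal, which also removes the enone from further hydrogen-atom transfer; the closest known reactions are the Co/Et3SiH/O2 γ-peroxidation of α,β,γ,δ-unsaturated esters and the Mn(dpm)3/PhSiH3/O2 α-hydroperoxidation of enones, and C3 is formed racemic.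

**Step 5**
Reactants: 13 methyl 2-(6-hexadecyl-6-hydroxy-3,6-dihydro-1,2-dioxin-3-yl)acetate
Product: 14 rac-methyl 2-[(3S*,6S*)-6-hexadecyl-6-methoxy-3,6-dihydro-1,2-dioxin-3-yl]acetate
Conditions: MeOH, TsOH·H2O (5 mol %), 4 Å MS, 23 °C; SiO2 separation of the C6 epimers (minor epimer re-equilibrated under the same conditions)
Reagents that add atoms: methanol (CO)
Why: Acid-catalysed hemiketal-to-ketal exchange through the peroxycarbenium ion is reversible, so C6 is set under thermodynamic control relative to C3 with OMe pseudoaxial (anomeric effect) and both carbon substituents pseudoequatorial, which is the cis (3S*,6S*) ketal; the preference is expected to be modest.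

**Step 6**
Reactants: 14 rac-methyl 2-[(3S*,6S*)-6-hexadecyl-6-methoxy-3,6-dihydro-1,2-dioxin-3-yl]acetate
Product: 15 methyl 2-[(3S,6S)-6-hexadecyl-6-methoxy-3,6-dihydro-1,2-dioxin-3-yl]acetate (6-epi-chondrillin)
Conditions: cupreidine 9-O-acetate (10 mol %), CH2Cl2, 0 → 23 °C, stopped at ca. 55–60 % conversion (chiral HPLC); SiO2
Reagents that add atoms: none
Why: Proposed new method: a kinetic resolution by enantioselective Kornblum–DeLaMare fragmentation, in which the bifunctional cinchona base (quinuclidine N as base, 6'-OH as hydrogen-bond donor to the peroxide) removes the single C3–H of the (3R,6R) enantiomer faster and converts it into a polar ene-dione while the (3S,6S) ketal is recovered unchanged (50 % maximum); the closest known reaction is the cinchona-catalysed desymmetrising Kornblum–DeLaMare rearrangement of meso endoperoxides, and no stereocentre of the recovered material is touched.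

**Compound list**
1 | 1-octyne | CCCCCCC#C | starting material
2 | 1-bromo-6-chlorohexane | ClCCCCCCBr | starting material
3 | 2-ethynylfuran | C#Cc1ccco1 | starting material
4 | lithium oct-1-yn-1-ide | [Li+].[C-]#CCCCCCC | intermediate
5 | 1-chlorotetradec-7-yne | CCCCCCC#CCCCCCCCl | intermediate
6 | lithium 2-(furan-2-yl)ethyn-1-ide | [Li+].[C-]#Cc1ccco1 | intermediate
7 | 2-(hexadeca-1,9-diyn-1-yl)furan | CCCCCCC#CCCCCCCC#Cc1ccco1 | intermediate
8 | 2-hexadecylfuran | CCCCCCCCCCCCCCCCc1ccco1 | intermediate
9 | methyl diazoacetate | COC(=O)C=[N+]=[N-] | starting material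
10 | methyl 3-hexadecyl-2-oxabicyclo[3.1.0]hex-3-ene-6-carboxylate (racemic, exo ester) | CCCCCCCCCCCCCCCCC1=CC2C(C(=O)OC)C2O1 | intermediate
11 | methyl (2E,4Z)-6-oxodocosa-2,4-dienoate | CCCCCCCCCCCCCCCCC(=O)/C=C\C=C\C(=O)OC | intermediate
12 | methyl (4Z)-3-hydroperoxy-6-oxodocos-4-enoate (racemic) | CCCCCCCCCCCCCCCCC(=O)/C=C\C(OO)CC(=O)OC | intermediate
13 | methyl 2-(6-hexadecyl-6-hydroxy-3,6-dihydro-1,2-dioxin-3-yl)acetate (racemic at C3, C6 anomer mixture) | CCCCCCCCCCCCCCCCC1(O)C=CC(CC(=O)OC)OO1 | intermediate
14 | rac-methyl 2-[(3S*,6S*)-6-hexadecyl-6-methoxy-3,6-dihydro-1,2-dioxin-3-yl]acetate (1:1 mixture of enantiomers, OMe cis to CH2CO2Me) | CCCCCCCCCCCCCCCC[C@@]1(OC)C=C[C@H](CC(=O)OC)OO1.CCCCCCCCCCCCCCCC[C@]1(OC)C=C[C@@H](CC(=O)OC)OO1 | intermediate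
15 | methyl 2-[(3S,6S)-6-hexadecyl-6-methoxy-3,6-dihydro-1,2-dioxin-3-yl]acetate (6-epi-chondrillin) | CCCCCCCCCCCCCCCC[C@@]1(OC)C=C[C@H](CC(=O)OC)OO1 | target

**Totals and risks**
Total step count: 6. Longest linear sequence: 6.

Step 4 (most likely to fail: H-atom transfer to C5 instead of C2, O2 capture at C5, or over-reduction). The fallback sets out from 11 and comes back at 14. Luche reduction (NaBH4, CeCl3, MeOH, −40 °C) gives methyl (2E,4Z)-6-hydroxydocosa-2,4-dienoate F2. O-Methylation (MeOTf, 2,6-di-tert-butyl-4-methylpyridine, CH2Cl2) gives methyl (2E,4Z)-6-methoxydocosa-2,4-dienoate F3. Radical-chain autoxidation (O2, NHPI cat., 35 °C) abstracts the doubly activated C6–H and traps O2 at C6, where the dienoate conjugation is retained, to give methyl (2E,4Z)-6-hydroperoxy-6-methoxydocosa-2,4-dienoate F4. Et2NH in CF3CH2OH then closes the ring by 6-exo peroxy-Michael addition, and brief treatment under the step 5 conditions delivers 14; the peroxide C–O bond is still made by a carbon radical and O2.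

Step 6 (selectivity factor of the kinetic resolution unknown). The fallback sets out from 13 and comes back at 15. Ketalisation of 13 with (−)-menthol (PPTS, 4 Å MS, CH2Cl2) gives diastereomeric menthyl ketals. Chromatography isolates the (3S) series, chiefly methyl 2-[(3S,6S)-6-hexadecyl-6-[(1R,2S,5R)-menthyloxy]-3,6-dihydro-1,2-dioxin-3-yl]acetate F5. Exchange in MeOH/TsOH then gives 15, since C6 re-equilibrates while C3 is untouched, and menthol is recovered.

Step 3 (carbenoid dimerisation, formal C–H insertion at C5 of the furan, or 4Z to 4E isomerisation). The fallback sets out from 8 and comes back at 11. Oxidative furan opening (NBS, NaHCO3, acetone/H2O, −15 °C) gives (2Z)-4-oxoicos-2-enal F1. Aldehyde-selective, E-selective Wittig olefination with Ph3P=CHCO2Me (CH2Cl2, 0 °C) then gives 11.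

**Further compounds**
F1 | step 3 | (2Z)-4-oxoicos-2-enal | CCCCCCCCCCCCCCCCC(=O)/C=C\C=O
F2 | step 4 | methyl (2E,4Z)-6-hydroxydocosa-2,4-dienoate (racemic) | CCCCCCCCCCCCCCCCC(O)/C=C\C=C\C(=O)OC
F3 | step 4 | methyl (2E,4Z)-6-methoxydocosa-2,4-dienoate (racemic) | CCCCCCCCCCCCCCCCC(OC)/C=C\C=C\C(=O)OC
F4 | step 4 | methyl (2E,4Z)-6-hydroperoxy-6-methoxydocosa-2,4-dienoate (racemic) | CCCCCCCCCCCCCCCCC(OC)(OO)/C=C\C=C\C(=O)OC
F5 | step 6 | methyl 2-[(3S,6S)-6-hexadecyl-6-[(1R,2S,5R)-menthyloxy]-3,6-dihydro-1,2-dioxin-3-yl]acetate | CCCCCCCCCCCCCCCC[C@@]1(O[C@@H]2C[C@H](C)CC[C@H]2C(C)C)C=C[C@H](CC(=O)OC)OO1
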